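Readings and results are calculated for an exercise; noise was put on by code.

The birch run, charged with E at 0.43 M and held at 124 °C, stands at 3 % of its charge as Z after 6.00 h. The colder oak run, charged at 0.031 M, holds 35 % after 60.0 h. So the last readings come to 0.00500 h⁻¹ of the charge per hour in birch and 0.00583 h⁻¹ in oak, two figures that a scatter of 2 percentage points on birch's reading does not part, and a plain step first order in E is not excluded. But X starts out of solution and is held at the same level in both runs, so the reckoning here tries another reading: it assumes the entry of X to be the rate-limiting step in birch and the same constant feed to hold in the new flasks.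

| setting | oak | birch | grey | teal | blue | amber | ochre | red |
|---|---|---|---|---|---|---|---|---|
| E | 0.031 M | 0.43 M | 0.25 M | 0.040 M | 0.50 M | 0.15 M | 0.15 M | 0.10 M |
| X | 42 mM (held) | 42 mM (held) | 42 mM (held) | 42 mM (held) | 42 mM (held) | 42 mM (held) | 42 mM (held) | 42 mM (held) |
| temperature | 80 °C | 124 °C | 130 °C | 120 °C | 140 °C | 120 °C | 100 °C | 60 °C |
| remark | run made earlier | run made earlier |  |  |  |  |  |  |
| time |  |  | 20 h | 20 h | 20 h | 20 h | 20 h | 20 h |

- oak (time / h: Z / %): 8.00: 5; 15.0: 5; 20.0: 8; 30.0: 17; 40.0: 28; 60.0: 35
- birch (time / h: Z / %): 1.00: 0; 2.00: 0; 2.50: 0; 4.00: 3; 5.00: 2; 6.00: 3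

(readings scatter by 2 percentage points)

- at the start none of X is in solution
- a reading or a percentage of Z counts all its forms, free or not

1. the flasks by amount of Z, in percent of the E charged, highest first, at 20 h (grey / teal / blue / amber / ochre / red)
2. the amount of Z, in percent of the E charged of the flask you put first, at 20 h
3. the amount of Z, in percent of the E charged of the flask you put last, at 20 h

A constant rate integrates to rate times time. The last birch readings, summed over their times, give 2.29 mM h⁻¹, the feed rate: the E that entering X can turn per hour. It is rough, since each reading carries 2 points. Feed rate times time, divided by the charge, is the feed budget, a fraction of the charge. At 20 h blue has 9.17 %, grey 18.3 % and amber 30.6 %, but teal has 115 %, more than its charge. So teal is not capped by the feed, and, hotter than oak, it is expected above oak's 35 %. Red, colder than oak, is expected last, below oak's 8 % at 20.0 h.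

The forecast gives teal > amber > ochre > grey > blue > red, with 30 % on top (range 20 % to 45 %) and 1 % at the bottom (range 0 % to 3 %). It reads “a ceiling of about 0.012 M Z, independent of E”, where the reckoning here has a rate.

The flasks give teal > amber > ochre > grey > blue > red, with 64.2 % in teal and 2.60 % in red.

    D ⇌ Z, rate k1*(cs1 - [Z]) while solid is left; crystals form when [Z] > cs1 (solubility = 2.40 mM, k = 0.00318 min⁻¹)
    E + Z → G (k = 4.33 × 10⁻⁴ M⁻¹ min⁻¹, Ea = 97.0 kJ mol⁻¹)
    E + L → Z, rate k3*[E]*[L]^0.5 (k = 0.00268 M⁻⁰·⁵ min⁻¹, Ea = 72.0 kJ mol⁻¹)
    X ⇌ L, rate k4*(csat - [L]) (kL = 0.00121 min⁻¹)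
    (constants at 100 °C)

Teal's Z, crystals D counted in, lies above the forecast's range and below its budget of 115 %, with E at 33.8 % still there at 20.0 h. The neighbouring flask is teal charged with E at 0.16 M, time and temperature held. The same feed rate gives it a budget of 28.6 %, less than teal's. That neighbour stands at Z 32.5 %, with G at 4.73 % and E at 63 %.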